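**Plan**

Labels and enabling feature: the oxolane is O1, C2 (aryl), C3 (CH2OH), C4 (arylmethyl), C5; the side chain is Cα (carbinol), Cβ (aryloxy), Cγ (CH2OH). C4 is a CH that carries the benzylic CH2 of the central guaiacyl ring. It lies between C5H2 (on O1) and C3, which is also a CH2 at the lactone level. Arene–CH2–C4–C5 is therefore the eugenol skeleton, C3 plus the hydroxymethyl carbon are a ketene C2 unit, and the core maps onto a mirror-symmetric 3-(arylmethyl)cyclobutanone.
Cuts, in retrosynthetic order: the two phenolic O–benzyl bonds; Cα–Cβ (glycolate aldol) and the central aryl-O–CH2 bond (alkylation); O1–C2 (benzylic etherification); C2–C3 (lactone aldol); O1–C5 (oxygen insertion); the two ring bonds made by the [2+2] cycloaddition.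
Forward: eugenol gives the cyclobutanone, oxygen insertion gives the butyrolactone, and aldol, reduction and closure give the oxolane. Phenol release, alkylation with the bromoacetyl imide, a second aldol, reduction and hydrogenolysis follow.
Stereochemistry: C4 (R) comes from the chiral catalyst of the Baeyer–Villiger step, C3 (R) from C4 (anti aldol), and C2 (S) from C3 (trans-selective closure). Cα and Cβ (R,R, threo) come from (S)-4-benzyl-2-oxazolidinone in a boron syn aldol.

Key step: step 4

Assumption: the (S)-phosphoric acid is taken to deliver (R)-8. The sense is to be checked on the first run against the sign of rotation of known (R)-β-arylmethyl-γ-butyrolactones, and the equally available (R)-acid is used if it proves opposite.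

**Route**

Step 1
Reactants: 1 eugenol (4-allyl-2-methoxyphenol)
Product: 2 4-allyl-2-methoxy-1-(triisopropylsilyloxy)benzene (O-TIPS-eugenol)
Conditions: TIPSCl, imidazole, DMF, rt
Reagents that add atoms: triisopropylsilyl chloride, CC(C)[Si](Cl)(C(C)C)C(C)C
Why: Silyl ether formation (substitution at silicon, imidazole as base and nucleophilic catalyst) is routine for phenols, and the bulky aryl TIPS ether withstands zinc, acetic acid, peroxide, amide base and hydride yet leaves with fluoride beside benzyl ethers.

Step 2
Reactants: 2 O-TIPS-eugenol; 3 trichloroacetyl chloride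
Product: 5 (±)-2,2-dichloro-3-[(3-methoxy-4-triisopropylsilyloxyphenyl)methyl]cyclobutanone, via dichloroketene 4 (not isolated)
Conditions: Zn–Cu couple, DME (binds ZnCl2), Et2O, slow addition of 3, reflux
Reagents that add atoms: none
Why: Zinc dechlorinates 3 to dichloroketene, whose thermal [2+2] ketene–alkene cycloaddition with terminal alkenes such as allylarenes is well known and joins the carbonyl carbon to the terminal CH2, so the arylmethyl group sits at C3 (the stereocentre formed is racemic and disappears in step 3).

Step 3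
Reactants: 5 dichlorocyclobutanone
Product: 6 3-[(3-methoxy-4-triisopropylsilyloxyphenyl)methyl]cyclobutanone (achiral)
Conditions: Zn dust, AcOH, rt
Reagents that add atoms: none
Why: Reductive dehalogenation of an α,α-dichloroketone with zinc in acetic acid (via zinc enolates) is the standard sequel to dichloroketene cycloaddition, leaves ketone, silyl ether and arene alone, and gives a ketone with a mirror plane through C1 and C3.

Step 4
Reactants: 6 3-(arylmethyl)cyclobutanone
Product: 8 (R)-4-[(3-methoxy-4-triisopropylsilyloxyphenyl)methyl]dihydrofuran-2(3H)-one, via Criegee hydroperoxy hemiketal 7 (not isolated)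
Conditions: (S)-3,3'-di(pyren-1-yl)-H8-BINOL hydrogen phosphate (10 mol %), 30% aq H2O2 (1.5 equiv), CHCl3, −40 °C
Reagents that add atoms: hydrogen peroxide, OO
Why: The phosphoric acid binds ketone and H2O2 at once (P–OH to C=O, P=O to HOOH), so peroxide adds to the strained carbonyl and gives the Criegee hydroperoxy hemiketal 7, still held by the chiral phosphate. In the rate- and stereo-determining step the acid protonates the outer peroxide oxygen, and the ring CH2 antiperiplanar to the O–O bond shifts from carbon to oxygen with loss of water, which creates the O1–C5 bond. The closest known reaction type is the chiral Brønsted-acid-catalysed (likewise metal- or monooxygenase-catalysed) Baeyer–Villiger desymmetrisation of 3-aryl- and 3-benzylcyclobutanones to β-substituted γ-butyrolactones. The oxolan-2-one ring is not closed end to end but arises by ring expansion, a 1,2-shift that inserts oxygen into the four-membered ring (4 → 5). No bond at C4 changes: it becomes stereogenic only because its two CH2 arms become different, and which arm migrates (hence R) is decided by the pyrenyl-walled pocket of the catalyst alone, since the substrate has a mirror plane. The step needs enantiotopic-group selectivity (from the catalyst) and chemoselectivity (from the substrate): strain release lets the oxidation run at −40 °C, where the silyl-capped guaiacyl ring and the benzylic CH2 are inert, and because both arms are constitutionally alike no regiochemical question arises.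

Step 5
Reactants: 9 vanillin
Product: 10 4-benzyloxy-3-methoxybenzaldehyde (O-benzylvanillin)
Conditions: BnBr, K2CO3, DMF, rt
Reagents that add atoms: benzyl bromide, BrCc1ccccc1
Why: Williamson ether synthesis on the acidic vanillin phenol, with benzyl chosen because it survives base, hydride, mild acid and fluoride and because both copies fall together in the last step.

Step 6
Reactants: 8 (R)-lactone; 10 O-benzylvanillin
Product: 12 (3S,4R)-3-[(4-benzyloxy-3-methoxyphenyl)(hydroxy)methyl]-4-[(3-methoxy-4-triisopropylsilyloxyphenyl)methyl]dihydrofuran-2(3H)-one (both carbinol epimers), via lithium enolate 11 (not isolated)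
Conditions: LDA, THF, −78 °C; 10, −78 °C; AcOH quench at −78 °C
Reagents that add atoms: none
Why: In this aldol addition of a γ-butyrolactone lithium enolate the aldehyde approaches the planar enolate anti to the C4 arylmethyl group, which sets C3 trans to C4, while the carbinol carbon forms as an epimer mixture that does not matter because it is ionised in step 8.

Step 7
Reactants: 12 aldol lactone
Product: 13 (2R,3R)-2-[(4-benzyloxy-3-methoxyphenyl)(hydroxy)methyl]-3-[(3-methoxy-4-triisopropylsilyloxyphenyl)methyl]butane-1,4-diol (both carbinol epimers)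
Conditions: LiAlH4, THF, 0 °C; H2O/aq NaOH work-up
Reagents that add atoms: none
Why: Lithium aluminium hydride reduction of a lactone to the 1,4-diol touches no stereocentre, outruns retro-aldol cleavage at 0 °C, and spares benzyl and aryl TIPS ethers.

Step 8
Reactants: 13 triol
Product: 14 [(2S,3R,4R)-2-(4-benzyloxy-3-methoxyphenyl)-4-[(3-methoxy-4-triisopropylsilyloxyphenyl)methyl]oxolan-3-yl]methanol (4-O-benzyl-4'-O-TIPS-lariciresinol)
Conditions: (±)-CSA (10 mol %), CH2Cl2, 0 °C; Et3N quench as soon as 13 is consumed
Reagents that add atoms: none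
Why: In this acid-catalysed SN1 cycloetherification (5-exo closure, known for benzylic triols of this lignan type) both carbinol epimers ionise to one p-alkoxybenzyl cation, only the C5 hydroxyl reaches it through a five-membered transition state (the other would give an oxetane), and closure places the aryl group trans to the C3 hydroxymethyl group, which sets C2 as S and turns the trans lactone relationship into the 3,4-cis oxolane.

Step 9
Reactants: 14 oxolane alcohol
Product: 15 [(2S,3R,4R)-2-(4-benzyloxy-3-methoxyphenyl)-4-[(3-methoxy-4-triisopropylsilyloxyphenyl)methyl]oxolan-3-yl]methyl acetate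
Conditions: Ac2O, pyridine, DMAP (cat.), CH2Cl2, 0 °C → rt
Reagents that add atoms: acetic anhydride, CC(=O)OC(C)=O
Why: DMAP-catalysed esterification hides the only free hydroxyl from the boron triflate of step 13, and acetate is chosen because the borohydride of step 14 removes it without a separate step.

Step 10
Reactants: 15 acetate
Product: 16 [(2S,3R,4R)-2-(4-benzyloxy-3-methoxyphenyl)-4-[(4-hydroxy-3-methoxyphenyl)methyl]oxolan-3-yl]methyl acetate
Conditions: TBAF, AcOH (1:1), THF, 0 °C
Reagents that add atoms: none
Why: Fluoride-induced desilylation of aryl silyl ethers is fast at 0 °C because phenoxide is a good leaving group, and the acetic acid buffer keeps the phenoxide from attacking the acetate.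

Step 11
Reactants: 17 (S)-4-benzyl-2-oxazolidinone
Product: 19 (S)-4-benzyl-3-(bromoacetyl)oxazolidin-2-one, via N-lithio oxazolidinone 18 (not isolated)
Conditions: n-BuLi, THF, −78 °C; BrCH2COBr, −78 → 0 °C
Reagents that add atoms: bromoacetyl bromide, O=C(Br)CBr
Why: N-Acylation of a lithiated oxazolidinone with an acid halide is the standard entry to acyl imides, the acyl bromide reacts far faster than the alkyl bromide at −78 °C, and the auxiliary stereocentre is not involved.

Step 12
Reactants: 16 phenol; 19 bromoacetyl imide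
Product: 20 (S)-4-benzyl-3-{[4-({(3R,4R,5S)-4-(acetoxymethyl)-5-(4-benzyloxy-3-methoxyphenyl)oxolan-3-yl}methyl)-2-methoxyphenoxy]acetyl}oxazolidin-2-one
Conditions: K2CO3, MeCN, rt
Reagents that add atoms: none
Why: In this Williamson ether synthesis the potassium phenoxide displaces the strongly activated α-carbonyl bromide by SN2 under conditions mild enough for acetate and imide.

Step 13
Reactants: 20 aryloxyacetyl imide; 10 O-benzylvanillin
Product: 22 (S)-4-benzyl-3-[(2S,3R)-3-(4-benzyloxy-3-methoxyphenyl)-3-hydroxy-2-(aryloxy)propanoyl]oxazolidin-2-one (aryl = 4-{[(3R,4R,5S)-4-(acetoxymethyl)-5-(4-benzyloxy-3-methoxyphenyl)oxolan-3-yl]methyl}-2-methoxyphenyl), via Z-dibutylboron enolate 21 (not isolated)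
Conditions: Bu2BOTf, Et3N, CH2Cl2, −78 → 0 °C; 10, −78 → 0 °C; pH 7 buffer, MeOH, 30% H2O2, 0 °C
Reagents that add atoms: none
Why: In this Evans boron syn glycolate aldol (known for alkoxy- and aryloxyacetyl imides) the Z-boron enolate reacts through a closed Zimmerman–Traxler chair with the auxiliary benzyl group blocking one enolate face, which sets Cβ and Cα in the syn (= threo) relation with the absolute sense that becomes (R,R) after reduction.

Step 14
Reactants: 22 aldol imide
Product: 23 (1R,2R)-1-(4-benzyloxy-3-methoxyphenyl)-2-[4-({(3R,4R,5S)-5-(4-benzyloxy-3-methoxyphenyl)-4-(hydroxymethyl)oxolan-3-yl}methyl)-2-methoxyphenoxy]propane-1,3-diol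
Conditions: LiBH4 (excess), MeOH, THF, 0 °C → rt
Reagents that add atoms: none
Why: Reductive cleavage of an N-acyl oxazolidinone with lithium borohydride gives the primary alcohol without epimerisation at Cβ and frees the auxiliary for recovery, while the methanol-activated excess reagent also reduces off the acetate.

Step 15
Reactants: 23 dibenzyl ether
Product: 24 target, (1R,2R)-1-(4-hydroxy-3-methoxyphenyl)-2-[4-({(3R,4R,5S)-5-(4-hydroxy-3-methoxyphenyl)-4-(hydroxymethyl)oxolan-3-yl}methyl)-2-methoxyphenoxy]propane-1,3-diol
Conditions: H2 (1 atm), 10% Pd/C, EtOAc–EtOH, rt, stopped after uptake of 2 equiv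
Reagents that add atoms: none
Why: In catalytic hydrogenolysis phenolic benzyl ethers are cleaved at 1 atm much faster than a secondary benzylic alcohol or a cyclic benzylic ether, so both phenols are released without touching a stereocentre.

**Compound list**

1 | eugenol | C=CCc1ccc(O)c(OC)c1 | starting material
2 | 4-allyl-2-methoxy-1-(triisopropylsilyloxy)benzene | C=CCc1ccc(O[Si](C(C)C)(C(C)C)C(C)C)c(OC)c1 | intermediate
3 | trichloroacetyl chloride | O=C(Cl)C(Cl)(Cl)Cl | starting material
4 | dichloroketene (not isolated) | ClC(Cl)=C=O | intermediate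
5 | (±)-2,2-dichloro-3-[(3-methoxy-4-triisopropylsilyloxyphenyl)methyl]cyclobutanone | COc1cc(CC2CC(=O)C2(Cl)Cl)ccc1O[Si](C(C)C)(C(C)C)C(C)C | intermediate
6 | 3-[(3-methoxy-4-triisopropylsilyloxyphenyl)methyl]cyclobutanone | COc1cc(CC2CC(=O)C2)ccc1O[Si](C(C)C)(C(C)C)C(C)C | intermediate
7 | 1-hydroperoxy-3-[(3-methoxy-4-triisopropylsilyloxyphenyl)methyl]cyclobutan-1-ol, Criegee adduct (not isolated) | COc1cc(CC2CC(O)(OO)C2)ccc1O[Si](C(C)C)(C(C)C)C(C)C | intermediate
8 | (R)-4-[(3-methoxy-4-triisopropylsilyloxyphenyl)methyl]dihydrofuran-2(3H)-one | COc1cc(C[C@@H]2CC(=O)OC2)ccc1O[Si](C(C)C)(C(C)C)C(C)C | intermediate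
9 | vanillin | COc1cc(C=O)ccc1O | starting material
10 | 4-benzyloxy-3-methoxybenzaldehyde | COc1cc(C=O)ccc1OCc1ccccc1 | intermediate
11 | lithium enolate of 8 (not isolated) | COc1cc(C[C@@H]2C=C(O[Li])OC2)ccc1O[Si](C(C)C)(C(C)C)C(C)C | intermediate
12 | (3S,4R)-aldol lactone, carbinol carbon as epimer mixture | COc1cc(C[C@H]2COC(=O)[C@@H]2C(O)c3ccc(OCc4ccccc4)c(OC)c3)ccc1O[Si](C(C)C)(C(C)C)C(C)C | intermediate
13 | (2R,3R)-triol, carbinol carbon as epimer mixture | COc1cc(C[C@@H](CO)[C@H](CO)C(O)c2ccc(OCc3ccccc3)c(OC)c2)ccc1O[Si](C(C)C)(C(C)C)C(C)C | intermediate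
14 | (2S,3R,4R)-oxolane alcohol (4-O-benzyl-4'-O-TIPS-lariciresinol) | COc1cc(C[C@H]2CO[C@H](c3ccc(OCc4ccccc4)c(OC)c3)[C@H]2CO)ccc1O[Si](C(C)C)(C(C)C)C(C)C | intermediate
15 | acetate of 14 | COc1cc(C[C@H]2CO[C@H](c3ccc(OCc4ccccc4)c(OC)c3)[C@H]2COC(C)=O)ccc1O[Si](C(C)C)(C(C)C)C(C)C | intermediate
16 | free central phenol, acetate retained | COc1cc(C[C@H]2CO[C@H](c3ccc(OCc4ccccc4)c(OC)c3)[C@H]2COC(C)=O)ccc1O | intermediate
17 | (S)-4-benzyl-2-oxazolidinone | O=C1N[C@@H](Cc2ccccc2)CO1 | starting material
18 | N-lithio-(S)-4-benzyl-2-oxazolidinone (not isolated) | [Li]N1[C@@H](Cc2ccccc2)COC1=O | intermediate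
19 | (S)-4-benzyl-3-(bromoacetyl)oxazolidin-2-one | O=C(CBr)N1[C@@H](Cc2ccccc2)COC1=O | intermediate
20 | aryloxyacetyl imide | COc1cc(C[C@H]2CO[C@H](c3ccc(OCc4ccccc4)c(OC)c3)[C@H]2COC(C)=O)ccc1OCC(=O)N5[C@@H](Cc6ccccc6)COC5=O | intermediate
21 | (Z)-dibutylboron enolate of 20 (not isolated) | COc1cc(C[C@H]2CO[C@H](c3ccc(OCc4ccccc4)c(OC)c3)[C@H]2COC(C)=O)ccc1O/C=C(\OB(CCCC)CCCC)N5[C@@H](Cc6ccccc6)COC5=O | intermediate
22 | (2S,3R)-syn aldol imide | COc1cc([C@@H](O)[C@@H](C(=O)N5[C@@H](Cc6ccccc6)COC5=O)Oc2ccc(C[C@H]3CO[C@H](c4ccc(OCc7ccccc7)c(OC)c4)[C@H]3COC(C)=O)cc2OC)ccc1OCc8ccccc8 | intermediate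
23 | (1R,2R)-triol dibenzyl ether | COc1cc([C@@H](O)[C@@H](CO)Oc2ccc(C[C@H]3CO[C@H](c4ccc(OCc5ccccc5)c(OC)c4)[C@H]3CO)cc2OC)ccc1OCc6ccccc6 | intermediate
24 | CNP0158473.2 | COc1cc([C@@H](O)[C@@H](CO)Oc2ccc(C[C@H]3CO[C@H](c4ccc(O)c(OC)c4)[C@H]3CO)cc2OC)ccc1O | target

**Step count**

Total step count: 15.
Longest linear sequence: 13 steps from eugenol (steps 1–4, 6–10, 12–15).

**Steps most likely to fail**

Step 4. The arene is insulated from the ring by one CH2, so discrimination between the two enantiotopic arms may be too weak for a single enantiomer. Any minor antipode carried forward would become a diastereomer only once the auxiliary is attached (20, 22).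

Fallback by resolution, setting out from 6. An achiral Baeyer–Villiger oxidation (mCPBA, NaHCO3, CH2Cl2) would give the racemic lactone F1. AlMe3-mediated aminolysis with (S)-1-phenylethylamine opens it to the (3R,1'S)-hydroxy amide F2 and the (3S,1'S)-hydroxy amide F3, which are separated by crystallisation or chromatography. Heating F2 with TsOH·H2O in toluene relactonises it, and the route is rejoined at 8.

Step 8. Friedel–Crafts attack of the electron-rich central ring on the benzylic cation (six-membered carbocycle formation) can compete with closure. Acid-induced re-ionisation of the product can also erode the selectivity at C2.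

Fallback, setting out from 13. Brief hydrogenolysis (H2, Pd/C, EtOAc) would free the para-hydroxyl group and give the phenolic triol F4. With that hydroxyl the benzylic alcohol loses water under very weak acid (PPTS or dilute AcOH, rt) to the neutral p-quinone methide F5. The C5 hydroxyl adds to it in conjugate fashion to give 4'-O-TIPS-lariciresinol F6, the mode of closure known for the free-phenol triols of this lignan family. Phenol-selective benzylation (BnBr, K2CO3, acetone) returns to 14.

Step 12. Attack of the phenoxide at the imide carbonyl (acyl transfer) or base-induced breakdown of the bromoacetyl imide may compete with the SN2 displacement.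

Fallback, setting out from 16. Alkylation with allyl bromoacetate (K2CO3, acetone) would give the allyl aryloxyacetate F7. Pd(PPh3)4 and morpholine remove the allyl group to leave the aryloxyacetic acid F8. Pivaloyl chloride and Et3N convert it into the mixed pivalic anhydride F9, which acylates the N-lithio oxazolidinone 18 (from 17 and n-BuLi), and the route is rejoined at 20.

Further compounds
F1 | step 4 | (±)-4-[(3-methoxy-4-triisopropylsilyloxyphenyl)methyl]dihydrofuran-2(3H)-one | COc1cc(CC2CC(=O)OC2)ccc1O[Si](C(C)C)(C(C)C)C(C)C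
F2 | step 4 | (3R)-4-hydroxy-3-[(3-methoxy-4-triisopropylsilyloxyphenyl)methyl]-N-[(1S)-1-phenylethyl]butanamide | COc1cc(C[C@@H](CO)CC(=O)N[C@@H](C)c2ccccc2)ccc1O[Si](C(C)C)(C(C)C)C(C)C
F3 | step 4 | (3S)-4-hydroxy-3-[(3-methoxy-4-triisopropylsilyloxyphenyl)methyl]-N-[(1S)-1-phenylethyl]butanamide | COc1cc(C[C@H](CO)CC(=O)N[C@@H](C)c2ccccc2)ccc1O[Si](C(C)C)(C(C)C)C(C)C
F4 | step 8 | (2R,3R)-2-[hydroxy(4-hydroxy-3-methoxyphenyl)methyl]-3-[(3-methoxy-4-triisopropylsilyloxyphenyl)methyl]butane-1,4-diol (carbinol epimers) | COc1cc(C[C@@H](CO)[C@H](CO)C(O)c2ccc(O)c(OC)c2)ccc1O[Si](C(C)C)(C(C)C)C(C)C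
F5 | step 8 | p-quinone methide from F4 (transient, alkene geometry not defined) | COc1cc(C[C@@H](CO)[C@H](CO)C=C2C=CC(=O)C(OC)=C2)ccc1O[Si](C(C)C)(C(C)C)C(C)C
F6 | step 8 | 4'-O-TIPS-lariciresinol, (2S,3R,4R) | COc1cc(C[C@H]2CO[C@H](c3ccc(O)c(OC)c3)[C@H]2CO)ccc1O[Si](C(C)C)(C(C)C)C(C)C
F7 | step 12 | allyl aryloxyacetate of 16 | C=CCOC(=O)COc1ccc(C[C@H]2CO[C@H](c3ccc(OCc4ccccc4)c(OC)c3)[C@H]2COC(C)=O)cc1OC
F8 | step 12 | aryloxyacetic acid of 16 | OC(=O)COc1ccc(C[C@H]2CO[C@H](c3ccc(OCc4ccccc4)c(OC)c3)[C@H]2COC(C)=O)cc1OC
F9 | step 12 | mixed pivalic anhydride of F8 | CC(C)(C)C(=O)OC(=O)COc1ccc(C[C@H]2CO[C@H](c3ccc(OCc4ccccc4)c(OC)c3)[C@H]2COC(C)=O)cc1OC
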